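Friday's flask cannot hold 1.5 M of target if one substrate and one coupling partner make one target, for it was charged with less coupling partner than substrate. Whether that simple count holds is what two chemists disputed.

all flasks: coupling partner 1.05 M; free catalyst 220 mM

| flask | substrate | remark | time |
|---|---|---|---|
| alder | 0.12 M | run made earlier |  |
| elm | 1.8 M | run made earlier |  |
| Sunday's | 0.10 M |  | 6.0 min |
| Thursday's | 0.20 M |  | 6.0 min |
| Wednesday's | 0.40 M |  | 6.0 min |
| Tuesday's | 0.80 M |  | 6.0 min |
| Friday's | 1.5 M |  | 6.0 min |

- alder (time / min: target / %): 0.250: 58; 0.667: 85; 1.33: 97; 2.00: 98; 2.50: 101; 3.00: 99; 4.00: 100
- elm (time / min: target / %): 0.667: 50; 1.33: 56; 2.00: 54; 2.50: 55; 3.00: 56; 4.00: 61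

(standard deviation of a reading: 1.5 percentage points)

- [target] at the end for Sunday's, Thursday's, Wednesday's, Tuesday's, Friday's, in this order
- the shape of the row from first to last (falls all the way / rises all the way / rises, then falls / hardly changes / falls, then rises)

- "hardly changes" means that all values lie within two and a half points (for a concentration: within two and a half percent of the largest)

The first chemist starts from the alder run. It stood at 97% after 1.33 min, with coupling partner far above substrate. She therefore treats the partner as constant, the pseudo-first-order picture, and expects each substrate charge to be consumed within 6.0 min. Elm's stall does not trouble her, since its last reading is 61% at 4.00 min and looks to her like a slow climb. So she gives Friday's its whole 1.5 M.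

The second chemist holds to one quantity, the ceiling: the smaller of the two charges divided by the substrate charge, which for Friday's is 70.0%. For elm the same division gives 58.3%. Elm's readings lie between 54% and 56% from 1.33 min to 3.00 min, just under that ceiling. The late reading stands 2.7 percentage points above it, but it is a single reading with a scatter of 1.5 points. On this view Friday's stops near 1.05 M, not at its full charge.

The forecast sides with the second chemist: 0.1 M, 0.2 M, 0.4 M, 0.79 M and 1.02 M, a row that rises all the way. In its words, “The 1.5 M charge should stop at the partner limit, about 1.0 M.”

The flask gives 0.100 M, 0.200 M, 0.400 M, 0.782 M and 1.04 M, a row that rises all the way.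

    substrate + coupling partner + free catalyst → target + free catalyst, rate k1*[substrate]*[coupling partner]*[free catalyst]/(1 + ([substrate]/sat1)) (4.72 M, k = 15.7 /M²/min)
    2 free catalyst → spent catalyst (k = 1.05 /M/min)

Friday's target stands at 69.6% of the substrate charged, on the ceiling of 70.0%, with 0.571% of the coupling partner left, so the partner is the limiting reagent there: without its depletion the same run ends at 1.50 M instead of 1.04 M. Friday's free catalyst falls to 26.5%, yet that loss makes no difference to its target. Sunday's, charged with far less substrate than coupling partner, is where the first chemist's picture belongs: 90.5% of its partner is left after 6.00 min, and its target stands at >99.9% of the substrate charged.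

(The readings were generated by integration for substances that don't exist, noise included.)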